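All runs are simulated on assumed constants, and the scatter is random.

A percentage point of the substrate charged, per hour, is the unit I reckon in here, and I picture target as a pool with a flow passing through it.

all flasks: substrate 0.35 M; gas phase 37 mM (held)

| charge | catalyst | remark | time |
|---|---|---|---|
| zeta | 0.36 mM | run made earlier |  |
| eta | 2.6 mM | run made earlier |  |
| red | 0.25 mM |  | 25 h |
| ochre | 0.50 mM |  | 25 h |
| blue | 1.0 mM |  | 25 h |
| grey | 2.0 mM |  | 25 h |

- zeta (time / h: target / %, substrate / %): 1.33: 1.9, 97.7; 2.50: 5.0, 96.1; 5.00: 8.3, 91.0; 10.0: 12.4, 83.7; 20.0: 13.0, 73.4
- eta (time / h: target / %, substrate / %): 1.50: 4.4, 95.1; 4.00: 9.8, 89.6; 8.00: 14.3, 82.7; 12.0: 15.1, 77.5; 20.0: 15.5, 69.4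

(readings scatter by 0.5 percentage points)

- at the start none of the gas is dissolved
- on the list of suspects stand: gas phase <-> dissolved gas; dissolved gas + target -> over-reaction product; substrate + dissolved gas + catalyst <-> catalyst + target
- "hardly changes" means that all values lie within two and a half points (for a concentration: within two and a half percent of the largest)

- amount of target at the end, in percent of the substrate charged for red, ochre, blue, grey, in this order
- the course of these numbers from the first flask to the last (falls all the way / rises all the way / hardly changes / rises, then falls / falls, then rises)

In the eta run, between 12.0 h and 20.0 h, substrate drops by 8.1 percentage points while target gains 0.4 points. So, as far as these readings show, nearly all of that substrate has passed through target and on to over-reaction product. Dividing the target present by this flow gives 15.3 h for the eta run.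

My objection is that one run proves little. The over-reaction step on the list of suspects holds no catalyst, so the zeta run, with 7.22 times less catalyst, should give about the same figure if dissolved gas stands alike in the two runs. Its last interval gives 12.6 h. The gap is 2.70 h, but the scatter of the substrate drop moves the eta figure by 1.34 h, so I cannot call the gap real. I carry their mean, 14.0 h, as the target lifetime, c(target) divided by the flow through it. It is a pseudo-first-order lifetime, valid while dissolved gas changes slowly.

The run of 25 h lasts 1.79 lifetimes, so by this estimate 16.8% of the target formed at the very start remains at the end, and I treat target at the end as a largely replaced pool.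

For the row, the readings at 20.0 h stand 2.5 points apart, right on the margin. But red has less catalyst than zeta and grey less than eta, so I expect red below 13.0% and grey below 15.5%. Substrate also keeps falling after 20.0 h, which can pull both ends down. With a scatter of 0.5 points on each reading, that spread stands too close to the margin to call, and I lean weakly to a course that hardly changes.

The forecast gives 12%, 13.4%, 14.6% and 15.3%, a target that “rises with catalyst and saturates toward the equilibrium ceiling”, and so rises all the way. That differs from my lean.

The flasks give 12.1%, 13.4%, 14.1% and 14.5%, a spread of 2.4 points, so the course reads: hardly changes. Target in grey goes from 15.6% at 12.5 h to 14.5% at 25.0 h.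

    gas phase ⇌ dissolved gas, rate k1*(csat - [dissolved gas]) (kL = 0.00710 min⁻¹)
    dissolved gas + target → over-reaction product (k = 0.0550 M⁻¹ min⁻¹)
    substrate + dissolved gas + catalyst ⇌ catalyst + target (K = 11.0 M⁻¹, k = 110 M⁻² min⁻¹)

With the lifetime, red's target of 12.1% should send 11 points into over-reaction product between 12.5 h and 25.0 h, and the flask shows 11 points. Grey's 14.5% should send 13 points, and grey shows 13 points.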